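## Structural features

The target (germacrane numbering: ring carbons C1–C10, lactone carbons C11–C13, methyl C14 on C10, hydroxymethyl C15 on C4) is a tricycle built on a ten-membered carbocycle. An oxygen bridge from C10 to C3 turns C1–C2–C3 into a 3(2H)-furanone (O, C3=C2, C1=O, C10), and a trans-fused α-methylene γ-lactone spans C6 (oxygen) and C7 (carbon C11). C6, C7 and C8 form a contiguous stereotriad (lactone oxygen, lactone carbon, (R)-2-methylbutanoyloxy); the quaternary C10 (methyl, bridge oxygen) lies one methylene (C9) away, and the fifth stereocentre is in the acyl side chain. The C4=C5 double bond is Z within the ring, carries the allylic C15 alcohol and forms a cross-conjugated dienone with the furanone. Fragile parts are the exo-methylene lactone (Michael acceptor), the vinylogous ester of the furanone, the epimerisable α-branched ester, and the 6,12-lactone, which can migrate to O8 whenever O8 is a free alkoxide. The real difficulty is twofold: the strained, oxygen-bridged ten-membered ring with its Z olefin, and the trans,cis relationships of the C6–C7–C8 triad beside it. The key step uses the fact that C6–O, C7–C11 and C8–O are the atoms of a 2,3-epoxy alcohol ester (O6 acylated, epoxide across C7–C8) whose C7 has been inverted by a carbon nucleophile hanging from O6, so that the lactone ring and two stereocentres come from one epoxide opening.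

## Logic of the disconnections

26 to 25 and 24: the C11=C13 double bond is cut to a C11 phosphonate and formaldehyde. The exo-methylene lactone is the most reactive group of 26 and is best made last. The gain is a non-electrophilic handle that survives tin, palladium, ruthenium and chromium chemistry. The forward olefination must run under base mild enough for the furanone and the O8 ester. The C15 silyl ether of 24 exists only to survive the oxidation that makes 24.

24 to 23: the C1 carbonyl and the C2=C3 double bond are traded for a C3 hemiketal hydroxyl and a C1=C2 double bond (oxidative 1,3-transposition in reverse). The reason is that 23 is exactly the oxidation level a metathesis can deliver. The demand is an oxidant that engages a hemiketal hydroxyl while O15 is masked.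

23 to 21 (through 22): the C1=C2 bond and the O–C3 bond are cut. This opens both the ten-membered ring and the oxygen bridge to an acyclic diene that already holds every stereocentre. The forward metathesis must give the Z enone; transannular hemiketal formation is relied on to pull it from the equilibrium, which needs a free C10 hydroxyl.

21 to 20 to 18: the C3–C4 bond is cut (acyl cross-coupling), then the C4–Sn and C5–H bonds (anti addition to the alkyne). The Z trisubstituted olefin is thereby traced to a linear alkyne. The demand is tin at C4 and anti delivery of hydrogen, so O15 is bared beforehand to steer the tin and is silylated again in the same flask.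

18 to 17 to 15 and 16: the silyl ethers are put back and the O8 ester is cut. O8 must be capped directly after it is released so that the lactone cannot move to it. The demand is acylation without epimerising the acid and before any basic step.

15 to 14 (key): the C7–C11 bond is cut, which opens the lactone ring and restores the C7–C8 epoxide. Two stereocentres and one ring are replaced by a trans epoxide and an ester tether on O6. The forward step needs 5-exo attack through carbon at C7 with inversion, and a way to quench the released O8 alkoxide.

14 to 12 and 13: the C12–O6 ester bond is cut. The demand is neutral esterification that does not trigger epoxide migration.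

12 to 11: the two C–O bonds of the epoxide are cut to the E allylic alcohol. C7 and C8 then depend on C6 and on the tartrate. The demand is the matched, erythro-selective reagent-controlled epoxidation, with the C10 vinyl group kept inert as a silyl ether.

11 to 9 and 10: the C5–C6 bond is cut to an enal and a terminal alkyne. The demand is catalyst-controlled 1,2-alkynylation of an enal.

9 to 7 (through 8): the C7=C8 bond is cut to a C8 aldehyde and a two-carbon ylide. The demand is E selectivity and no isolation of the β-silyloxy aldehyde.

7 to 6, 5, 4, 2 and 1: the C1=CH2 bond is cut to a lactol, and the lactone is traced to the two carboxyls of 1. The C10 stereocentre is bought, and the carboxyls are told apart by the dioxolanone that the α-hydroxy acid alone can form.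

## Other disconnections considered

Alternative 1: The cut takes C3 and C4 out of the ring. C2–C3 and C4–C5 are broken and C2–C5 re-joined, which contracts the ring to the eight-membered enone A1 carrying a C10–O ynol ether (C3≡C4–C15).
- Forward step: irradiation of A1 would add the tethered alkyne across C2=C5 (C2–C3 closes a five-membered oxygen ring). The cis-fused cyclobutene would then open thermally in a conrotatory 4π process to the nor-lactone A2.
- In favour: furanone and ring expansion arrive in one metal-free operation. A conrotatory opening of a cis-fused cyclobutene must place one E and one Z double bond in the enlarged ring. That is the arrangement of C2=C3 (E with respect to the ten-membered ring) and C4=C5 (Z) in the target, so both geometries follow from orbital symmetry. C1 is already a ketone.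
- Against: A1 hides the real problems. An eight-membered cis-enone with the trans-lactone and the C6–C8 triad still has to be made. A tertiary alkyl ynol ether must be put on the hindered C10 oxygen by strongly basic chemistry beside a lactone and an ester. Cyclooctenones isomerise and dimerise on irradiation. A2 lacks C13, so the methylene group would have to go in through a lactone enolate in the presence of the furanone and the side-chain ester.
- Comparison: for the macrocycle and furanone stage the alternative is the better one in step count (one step against cross-coupling, metathesis and oxidation) and in control of olefin geometry. For the lactone triad it offers nothing, whereas the chosen key step derives C7 and C8 from one catalytic epoxidation. The phosphonate handle of the chosen route is the safer ending. Both rest on known reaction types; the photochemical substrate is the less accessible.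

Alternative 2: The cut is the C1–C10 bond, which opens the furanone to the aldehyde A3 in which the C3 oxygen carries a β-alkoxy crotonate (C10=C9–C8 ester).
- Forward step: a chiral triazolium carbene would convert the C1 aldehyde into an acyl anion equivalent that adds to C10 (Stetter reaction). This closes the tetrahydrofuran-3-one A4 and sets the quaternary C10 by catalyst control.
- In favour: the oxygenated quaternary centre is made catalytically, and C1 arrives as a ketone, so no oxidative transposition is needed. On both points the alternative is the equal or the better of the chosen plan, which buys C10 from the chiral pool and needs a late oxidation.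
- Against: the acceptor is a β,β-disubstituted, electron-rich vinylogous carbonate and the aldehyde is aliphatic, which is at the edge of the known scope. A3 has a stereocentre at C3 that is later destroyed but would cause matched and mismatched behaviour. A4 must still be dehydrogenated to the furanone. The ten-membered ring and the whole C6–C7–C8 lactone triad remain to be built from the ester and the alkenyl iodide.
- Comparison: structurally it solves the isolated centre and leaves the hard contiguous ones. Mechanistically it is umpolung C–C formation against an SN2 epoxide opening, both of known type. In step economy it is behind, since ring closure, lactone and methylene group all follow.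

Alternative 3: The cut is the C1=C2 bond together with the O–C3 bond of the nor-lactone hemiketal A6, leading to the acyclic vinyl carbinol and vinyl ketone A5.
- Forward step: ring-closing metathesis of A5 would give the Z enone, and the C10 hydroxyl would add across the ring to C3 to give A6. Oxidative transposition would follow.
- In favour: one event makes the ten-membered ring, the Z C1=C2 bond and the oxygen bridge, and the hemiketal formation drives a reversible metathesis. The chosen route uses this same ring closure (21 to 23), so here the two are equal.
- Against it as the strategic step: it leaves the C6–C7–C8 triad to unspecified chemistry. A6 has no C13, so the methylene group must be introduced through a lactone enolate late, in the presence of the furanone and the ester. The oxidation of a hemiketal is not established.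
- Comparison: A5 lacks the bulky, acidic phosphonate of 21 and might undergo metathesis more cleanly, a point on which the alternative could be the better. The chosen plan adds a stereochemical solution for C7 and C8 and a safe precursor of the methylene group. Step counts for the ring-forming stage are the same.

Key step: step 10

Assumption: the (R,R) antipode of the ProPhenol ligand is taken to give the 4S carbinol 11 (Re-face attack on the enal, as in its other aldehyde alkynylations); should the sense be opposite on this substrate, the antipodal ligand is used and nothing else changes.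
Assumption: 10 is bought as such; it is the tert-butyldimethylsilyl ether of propargyl alcohol.

## Route

Step 1
Reactants: 1 (S)-citramalic acid
Product: 2 2-[(4S)-2,2,4-trimethyl-5-oxo-1,3-dioxolan-4-yl]acetic acid
Conditions: 2,2-dimethoxypropane, p-TsOH·H2O (cat.), rt
Reagents that add atoms: 2,2-dimethoxypropane, COC(C)(C)OC
Why: Acid-catalysed acetalisation of an α-hydroxy acid; the dioxolanone masks the tertiary hydroxyl and the C1 carboxyl together, leaves the β-carboxyl free and does not touch the stereocentre.

Step 2
Reactants: 2 2-[(4S)-2,2,4-trimethyl-5-oxo-1,3-dioxolan-4-yl]acetic acid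
Product: 4 (3S)-3-hydroxy-3-methyloxolan-2-one, via hydroxyethyl dioxolanone 3 (not isolated)
Conditions: BH3·SMe2, THF, 0 °C to rt; MeOH; then p-TsOH·H2O (cat.), CH2Cl2, rt
Reagents that add atoms: none
Why: Borane reduces the free carboxylic acid much faster than the dioxolanone ester (chemoselective acid reduction); under acid the new primary alcohol transesterifies onto the dioxolanone carbonyl, closing the γ-lactone and releasing acetone.

Step 3
Reactants: 4 (3S)-3-hydroxy-3-methyloxolan-2-one
Product: 5 (3S)-3-methyl-3-(triethylsilyloxy)oxolan-2-one
Conditions: Et3SiOTf, 2,6-lutidine, CH2Cl2, −78 to 0 °C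
Reagents that add atoms: triethylsilyl trifluoromethanesulfonate, CC[Si](CC)(CC)OS(=O)(=O)C(F)(F)F
Why: Silyl triflate with a hindered pyridine base is the standard silylation of a tertiary alcohol; the triethylsilyl ether survives hydride, ylide, zinc and titanium reagents and is removed by fluoride in step 12.

Step 4
Reactants: 5 (3S)-3-methyl-3-(triethylsilyloxy)oxolan-2-one
Product: 6 (3S)-3-methyl-3-(triethylsilyloxy)oxolan-2-ol (anomer mixture)
Conditions: i-Bu2AlH, CH2Cl2, −78 °C; aq. potassium sodium tartrate
Reagents that add atoms: none
Why: Partial reduction of a lactone to the lactol; the tetrahedral aluminate is stable at −78 °C and the quaternary α-carbon slows over-reduction.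

Step 5
Reactants: 6 (3S)-3-methyl-3-(triethylsilyloxy)oxolan-2-ol
Product: 7 (3S)-3-methyl-3-(triethylsilyloxy)pent-4-en-1-ol
Conditions: Ph3PCH3Br, n-BuLi, THF, 0 °C; then 6, 0 °C to rt
Reagents that add atoms: methyltriphenylphosphonium bromide, C[P+](c1ccccc1)(c1ccccc1)c1ccccc1.[Br-]
Why: Wittig methylenation of the lactol through its open hydroxy aldehyde; the α-carbon is quaternary so nothing can epimerise, and a lithium alkoxide at low temperature limits migration of the silyl group to the primary oxygen.

Step 6
Reactants: 7 (3S)-3-methyl-3-(triethylsilyloxy)pent-4-en-1-ol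
Product: 9 (2E,5S)-5-methyl-5-(triethylsilyloxy)hepta-2,6-dienal, via silyloxy pentenal 8 (not isolated)
Conditions: TEMPO (10 mol %), PhI(OAc)2, CH2Cl2, rt; then Ph3P=CHCHO, toluene, 60 °C
Reagents that add atoms: (triphenylphosphoranylidene)acetaldehyde, O=CC=P(c1ccccc1)(c1ccccc1)c1ccccc1
Why: Oxoammonium oxidation of the primary alcohol followed in the same flask by Wittig olefination with the formyl-stabilised ylide, which gives the E enal; the β-silyloxy aldehyde, prone to elimination, is never isolated.

Step 7
Reactants: 9 (2E,5S)-5-methyl-5-(triethylsilyloxy)hepta-2,6-dienal; 10 tert-butyldimethyl(prop-2-yn-1-yloxy)silane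
Product: 11 (4S,5E,8S)-1-(tert-butyldimethylsilyloxy)-8-methyl-8-(triethylsilyloxy)deca-5,9-dien-2-yn-4-ol
Conditions: Me2Zn, (R,R)-ProPhenol (20 mol %), Ph3P=O (40 mol %), toluene, 0 to 4 °C
Reagents that add atoms: none
Why: Catalytic asymmetric alkynylation of an aldehyde: Me2Zn metalates the alkyne and the dinuclear zinc–ProPhenol complex delivers the alkynyl group 1,2 to one face of the enal, so the C6 carbinol is set by the ligand; the remote C10 centre has no say.

Step 8
Reactants: 11 (4S,5E,8S)-1-(tert-butyldimethylsilyloxy)-8-methyl-8-(triethylsilyloxy)deca-5,9-dien-2-yn-4-ol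
Product: 12 (1R)-4-(tert-butyldimethylsilyloxy)-1-{(2R,3R)-3-[(2S)-2-methyl-2-(triethylsilyloxy)but-3-en-1-yl]oxiran-2-yl}but-2-yn-1-ol
Conditions: Ti(OiPr)4 (20 mol %), D-(−)-diisopropyl tartrate (24 mol %), t-BuOOH, 4 Å MS, CH2Cl2, −20 °C
Reagents that add atoms: tert-butyl hydroperoxide, CC(C)(C)OO
Why: Sharpless asymmetric epoxidation of a secondary allylic alcohol in its matched, fast-reacting sense; the D-(−)-tartrate titanium complex epoxidises the E alkene on the face that gives the erythro trans-epoxy alcohol, which sets C7 and C8. Any 4R epimer reacts slowly and is left behind, and the vinyl silyl ether and the alkyne are inert.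

Step 9
Reactants: 12 (1R)-4-(tert-butyldimethylsilyloxy)-1-{(2R,3R)-3-[(2S)-2-methyl-2-(triethylsilyloxy)but-3-en-1-yl]oxiran-2-yl}but-2-yn-1-ol; 13 (diethoxyphosphoryl)acetic acid
Product: 14 epoxy alcohol phosphonoacetate [(diethoxyphosphoryl)acetate of 12 at O6]
Conditions: DCC, DMAP (cat.), CH2Cl2, 0 °C to rt
Reagents that add atoms: none
Why: Steglich esterification of the secondary alcohol under neutral carbodiimide conditions, which avoid Payne rearrangement of the epoxy alcohol.

Step 10
Reactants: 14 epoxy alcohol phosphonoacetate
Product: 15 α-phosphono γ-lactone with free C8 hydroxyl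
Conditions: NaH, THF, 0 °C to rt; AcOH
Reagents that add atoms: none
Why: NaH removes the phosphonoacetate proton (the most acidic C–H of 14) and the carbanion attacks C7 from the side opposite the C7–O bond in an SN2 opening; the closest known reaction type is the intramolecular opening of epoxides by stabilised ester carbanions, the carbon counterpart of the base-induced closure of epoxy alcohol carbamates to oxazolidinones. The γ-lactone closes in the 5-exo-tet mode (the breaking C7–O bond lies outside the new ring); the exocyclic phosphoryl group carries the charge, so the carbanion lone pair can lie in the plane of the forming ring and the closure does not depend on an endocyclic ester enolate. C7 is set by inversion of the epoxide carbon, C8 keeps its epoxide C–O bond and configuration, C6 is untouched, and C11 settles trans to the C7 side chain by equilibration of the acidic phosphonate (it is lost in step 18 in any case). The step needs attack at C7 and not at C8 (6-endo), and through carbon and not through the enolate oxygen: the shorter tether with collinear approach available only at C7 secures the first, and the soft phosphorus-stabilised carbanion with sodium in THF the second. The released C8 alkoxide is protonated at once by the new phosphono lactone, the stronger acid, so the resting state is a lactone enolate that cannot translactonise to O8; acetic acid then gives 15. The silyl ethers, the alkyne and the vinyl group are spectators, and no base-sensitive ester is yet present.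

Step 11
Reactants: 15 α-phosphono γ-lactone with free C8 hydroxyl; 16 (2R)-2-methylbutanoic acid
Product: 17 8-O-[(2R)-2-methylbutanoyl] phosphono lactone
Conditions: DCC, DMAP (cat.), CH2Cl2, 0 °C
Reagents that add atoms: none
Why: Steglich esterification of the only free hydroxyl; 0 °C and catalytic DMAP keep the α-stereocentre of the acid intact, and capping O8 removes the possibility of lactone migration for the rest of the route.

Step 12
Reactants: 17 8-O-[(2R)-2-methylbutanoyl] phosphono lactone
Product: 18 C10,C15-diol (both silyl ethers of 17 removed)
Conditions: HF·pyridine, pyridine, THF, 0 °C to rt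
Reagents that add atoms: none
Why: Fluoride cleavage of both silyl ethers under buffered, non-basic conditions, so neither acyl migration from O8 to O10 nor enolisation of the phosphono lactone intervenes; the C15 hydroxyl is needed to direct step 13 and the C10 hydroxyl for step 15.

Step 13
Reactants: 18 C10,C15-diol
Product: 20 (4Z)-4-tributylstannyl alkene with C15 tert-butyldimethylsilyl ether and free C10 hydroxyl, via hydroxy stannane 19 (not isolated)
Conditions: Bu3SnH, [Cp*RuCl]4 (2 mol %), CH2Cl2, rt; then imidazole, t-BuMe2SiCl, 0 °C to rt
Reagents that add atoms: tributyltin hydride, CCCC[SnH](CCCC)CCCC; tert-butyldimethylsilyl chloride, CC(C)(C)[Si](C)(C)Cl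
Why: Ruthenium-catalysed trans-hydrostannation of a propargylic alcohol: hydrogen bonding of the C15 hydroxyl to the chloride ligand steers tin to the proximal C4 and hydrogen is delivered anti, so C6 and tin end up cis (the ring Z geometry). Silylating the primary alcohol in the same flask leaves the tertiary C10 hydroxyl free and avoids chromatography of the acid-sensitive hydroxy stannane.

Step 14
Reactants: 20 (4Z)-4-tributylstannyl alkene with C15 silyl ether
Product: 21 C3 acryloyl ketone (cross-conjugated divinyl ketone with free C10 hydroxyl)
Conditions: CH2=CHCOCl, Pd2(dba)3 (5 mol %), P(2-furyl)3 (20 mol %), BHT, THF, 45 °C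
Reagents that add atoms: acryloyl chloride, C=CC(=O)Cl
Why: Stille coupling of an acid chloride with an alkenylstannane, with retention of olefin geometry, installs C3 and C2; the weakly donating furylphosphine speeds transmetalation of the hindered stannane, and the tertiary alcohol does not react with the acid chloride without base.

Step 15
Reactants: 21 C3 acryloyl ketone
Product: 23 3,10-epoxy-3-hydroxy-1-ene hemiketal (11-phosphono and 15-O-silyl), via Z-enone macrocycle 22 (not isolated)
Conditions: RuCl2(H2IMes)(=CH-C6H4-2-OiPr) (second-generation Hoveyda–Grubbs catalyst, 10 mol %), toluene (1 mM), 80 °C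
Reagents that add atoms: none
Why: Ring-closing metathesis between the vinyl carbinol (initiation site) and the acryloyl group forms C1=C2 and the ten-membered ring. Metathesis is reversible, and the Z enone is drained from the equilibrium because its C10 hydroxyl adds across the ring to the C3 ketone, giving the cis-bridged hemiketal whose C3 configuration is dictated by C10; the trisubstituted C4=C5 olefin and the phosphono lactone take no part.

Step 16
Reactants: 23 3,10-epoxy-3-hydroxy-1-ene hemiketal
Product: 24 11-(diethoxyphosphoryl) 15-O-(tert-butyldimethylsilyl) furanone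
Conditions: pyridinium chlorochromate, NaOAc, 4 Å MS, CH2Cl2, rt
Reagents that add atoms: pyridinium chlorochromate, [O-][Cr](=O)(=O)Cl.c1cc[nH+]cc1
Why: Proposed new method: oxidative 1,3-transposition applied to a cyclic allylic hemiketal; the hemiketal hydroxyl forms a chromate ester of hexavalent chromium, a [3,3] shift moves the chromate to C1 while C2=C3 becomes the enol ether double bond, and oxidation of the secondary C1 chromate gives the 3(2H)-furanone. The open hydroxy enone tautomer has only a tertiary alcohol and cannot be oxidised, and O15 is silylated; the closest known reaction is the Babler–Dauben chlorochromate transposition of tertiary allylic alcohols to enones.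

Step 17
Reactants: 24 11-(diethoxyphosphoryl) 15-O-(tert-butyldimethylsilyl) furanone
Product: 25 11-(diethoxyphosphoryl) 15-hydroxy furanone
Conditions: HF·pyridine, pyridine, THF, 0 °C
Reagents that add atoms: none
Why: Fluoride cleavage of the primary allylic silyl ether under buffered conditions that the vinylogous ester, both esters and the acidic phosphonate tolerate.

Step 18
Reactants: 25 11-(diethoxyphosphoryl) 15-hydroxy furanone
Product: 26 target CNP0307052.2
Conditions: K2CO3, 37% aq. HCHO, THF, 0 °C to rt
Reagents that add atoms: formaldehyde, C=O
Why: Horner–Wadsworth–Emmons olefination of an α-phosphono lactone with formaldehyde under mild carbonate conditions; only the phosphonate C–H is acidic enough to react, so the α-methylene group is unveiled last and the ester, furanone and allylic alcohol are untouched.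

## Compound list

1 | (S)-citramalic acid [(2S)-2-hydroxy-2-methylbutanedioic acid] | OC(=O)[C@](C)(CC(=O)O)O | starting material
2 | 2-[(4S)-2,2,4-trimethyl-5-oxo-1,3-dioxolan-4-yl]acetic acid | CC1(C)OC(=O)[C@](C)(CC(=O)O)O1 | intermediate
3 | (5S)-5-(2-hydroxyethyl)-2,2,5-trimethyl-1,3-dioxolan-4-one | CC1(C)OC(=O)[C@](C)(CCO)O1 | intermediate
4 | (3S)-3-hydroxy-3-methyloxolan-2-one | O=C1OCC[C@]1(C)O | intermediate
5 | (3S)-3-methyl-3-(triethylsilyloxy)oxolan-2-one | O=C1OCC[C@]1(C)O[Si](CC)(CC)CC | intermediate
6 | (3S)-3-methyl-3-(triethylsilyloxy)oxolan-2-ol (anomer mixture) | OC1OCC[C@]1(C)O[Si](CC)(CC)CC | intermediate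
7 | (3S)-3-methyl-3-(triethylsilyloxy)pent-4-en-1-ol | OCC[C@](C)(O[Si](CC)(CC)CC)C=C | intermediate
8 | (3S)-3-methyl-3-(triethylsilyloxy)pent-4-enal | O=CC[C@](C)(O[Si](CC)(CC)CC)C=C | intermediate
9 | (2E,5S)-5-methyl-5-(triethylsilyloxy)hepta-2,6-dienal | O=C/C=C/C[C@](C)(O[Si](CC)(CC)CC)C=C | intermediate
10 | tert-butyldimethyl(prop-2-yn-1-yloxy)silane | C#CCO[Si](C)(C)C(C)(C)C | starting material
11 | (4S,5E,8S)-1-(tert-butyldimethylsilyloxy)-8-methyl-8-(triethylsilyloxy)deca-5,9-dien-2-yn-4-ol | O[C@H](C#CCO[Si](C)(C)C(C)(C)C)/C=C/C[C@](C)(O[Si](CC)(CC)CC)C=C | intermediate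
12 | (1R)-4-(tert-butyldimethylsilyloxy)-1-{(2R,3R)-3-[(2S)-2-methyl-2-(triethylsilyloxy)but-3-en-1-yl]oxiran-2-yl}but-2-yn-1-ol | O[C@H](C#CCO[Si](C)(C)C(C)(C)C)[C@H]1O[C@@H]1C[C@](C)(O[Si](CC)(CC)CC)C=C | intermediate
13 | (diethoxyphosphoryl)acetic acid | OC(=O)CP(=O)(OCC)OCC | starting material
14 | epoxy alcohol phosphonoacetate [(diethoxyphosphoryl)acetate of 12 at O6] | CCOP(=O)(OCC)CC(=O)O[C@H](C#CCO[Si](C)(C)C(C)(C)C)[C@H]1O[C@@H]1C[C@](C)(O[Si](CC)(CC)CC)C=C | intermediate
15 | α-phosphono γ-lactone with free C8 hydroxyl: diethyl {(3S,4R,5S)-5-[3-(tert-butyldimethylsilyloxy)prop-1-yn-1-yl]-4-[(1R,3S)-1-hydroxy-3-methyl-3-(triethylsilyloxy)pent-4-en-1-yl]-2-oxooxolan-3-yl}phosphonate | CCOP(=O)(OCC)[C@@H]1C(=O)O[C@H](C#CCO[Si](C)(C)C(C)(C)C)[C@H]1[C@H](O)C[C@](C)(O[Si](CC)(CC)CC)C=C | intermediate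
16 | (2R)-2-methylbutanoic acid | OC(=O)[C@H](C)CC | starting material
17 | 8-O-[(2R)-2-methylbutanoyl] phosphono lactone (ester of 15 at O8) | CCOP(=O)(OCC)[C@@H]1C(=O)O[C@H](C#CCO[Si](C)(C)C(C)(C)C)[C@H]1[C@H](OC(=O)[C@H](C)CC)C[C@](C)(O[Si](CC)(CC)CC)C=C | intermediate
18 | C10,C15-diol (17 without its silyl groups) | CCOP(=O)(OCC)[C@@H]1C(=O)O[C@H](C#CCO)[C@H]1[C@H](OC(=O)[C@H](C)CC)C[C@](C)(O)C=C | intermediate
19 | (4Z)-4-tributylstannyl alkene diol (tin on C4, hydrogen on C5, C6 and tin cis) | CCOP(=O)(OCC)[C@@H]1C(=O)O[C@H](/C=C(/CO)[Sn](CCCC)(CCCC)CCCC)[C@H]1[C@H](OC(=O)[C@H](C)CC)C[C@](C)(O)C=C | intermediate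
20 | C15 tert-butyldimethylsilyl ether of 19 (C10 hydroxyl free) | CCOP(=O)(OCC)[C@@H]1C(=O)O[C@H](/C=C(/CO[Si](C)(C)C(C)(C)C)[Sn](CCCC)(CCCC)CCCC)[C@H]1[C@H](OC(=O)[C@H](C)CC)C[C@](C)(O)C=C | intermediate
21 | C3 acryloyl ketone (4Z divinyl ketone, C10 hydroxyl free) | CCOP(=O)(OCC)[C@@H]1C(=O)O[C@H](/C=C(/CO[Si](C)(C)C(C)(C)C)C(=O)C=C)[C@H]1[C@H](OC(=O)[C@H](C)CC)C[C@](C)(O)C=C | intermediate
22 | (1Z,4Z)-10-hydroxy-3-oxo ten-membered dienone | CCOP(=O)(OCC)[C@@H]1C(=O)O[C@@H]2/C=C(/CO[Si](C)(C)C(C)(C)C)C(=O)/C=C\[C@@](C)(O)C[C@@H](OC(=O)[C@H](C)CC)[C@@H]12 | intermediate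
23 | 3,10-epoxy-3-hydroxy-1-ene hemiketal (11-phosphono, 15-O-silyl) | CCOP(=O)(OCC)[C@@H]1C(=O)O[C@@H]2/C=C(/CO[Si](C)(C)C(C)(C)C)[C@]3(O)/C=C\[C@](C)(C[C@@H](OC(=O)[C@H](C)CC)[C@@H]12)O3 | intermediate
24 | 11-(diethoxyphosphoryl) 15-O-(tert-butyldimethylsilyl) furanone | CCOP(=O)(OCC)[C@@H]1C(=O)O[C@@H]2/C=C(/CO[Si](C)(C)C(C)(C)C)C3=CC(=O)[C@](C)(C[C@@H](OC(=O)[C@H](C)CC)[C@@H]12)O3 | intermediate
25 | 11-(diethoxyphosphoryl) 15-hydroxy furanone | CCOP(=O)(OCC)[C@@H]1C(=O)O[C@@H]2/C=C(/CO)C3=CC(=O)[C@](C)(C[C@@H](OC(=O)[C@H](C)CC)[C@@H]12)O3 | intermediate
26 | target CNP0307052.2 | C=C1C(=O)O[C@@H]2/C=C(/CO)C3=CC(=O)[C@](C)(C[C@@H](OC(=O)[C@H](C)CC)[C@@H]12)O3 | target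

## Step count and risk

Total step count: 18. Longest linear sequence: 18 steps (1 to 26); 10, 13 and 16 are bought.

Least certain steps:

Step 16 (labelled). Chromate ester formation at the hindered bridgehead hemiketal may be slow, and acid-promoted ionisation of the allylic hemiketal could then lead to decomposition or over-oxidation instead of the sigmatropic shift. The fallback uses known chemistry, sets out from 23 and returns at 24. A palladium-catalysed Wacker-type oxidation of the C1=C2 double bond (Na2PdCl4 cat., t-BuOOH, aqueous acetic acid, 50 °C) is applied; this is the established oxidation of α,β-unsaturated carbonyl compounds to 1,3-dicarbonyl compounds, and the open tautomer 22 is such an enone. The new carbonyl goes to C1, the carbon remote from the doubly oxygenated C3, giving the keto hemiketal F1. This β-hydroxy ketone loses water in the acidic medium (or on brief treatment with p-toluenesulfonic acid) to give 24.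

Step 10 (key step). The ester tether must adopt its less favoured s-cis rotamer, so closure through the enolate oxygen, attack at C8, or base-induced acyl migration could outrun C–C bond formation. The fallback sets out from 12 and returns at 17.
- 12 is esterified with allyl hydrogen malonate (DCC, DMAP) to the allyl malonate F2.
- NaH in THF closes the lactone; the charge now sits in an ester outside the forming ring (enolexo closure), giving the α-allyloxycarbonyl lactone F3.
- Pd(PPh3)4 and morpholine remove the allyl group, and warming in toluene expels carbon dioxide to give the nor-lactone F4.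
- F4 is acylated with 16 (DCC, DMAP) to the ester F5.
- The lactone enolate of F5 is C-phosphorylated (LiN(iPr)2, ClP(O)(OEt)2, then a second equivalent of base for the 1,3-shift of phosphorus from oxygen to carbon) to give 17.

Step 14. Transmetalation of the hindered 1,1-disubstituted stannane may be slow, allowing protodestannylation or polymerisation of the acid chloride and of the vinyl ketone to compete. The fallback sets out from 20 and returns at 21. Iododestannylation (I2, CH2Cl2, 0 °C, retention) gives the alkenyl iodide F6. A carbonylative Stille coupling with tributyl(vinyl)stannane under CO (1 atm; Pd2(dba)3, AsPh3, THF, 50 °C) then builds the ketone from three components.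

Step 15. Oligomerisation or failure to close is possible because the vinyl carbinol is hindered, the enone is electron-poor and the ring is strained; closure to the E enone, which cannot form the hemiketal, is the other danger. The fallback sets out from 20 and returns at 23.
- The alkenyl iodide F6 is made as above.
- Cross-metathesis of its vinyl carbinol with crotonaldehyde (second-generation Hoveyda–Grubbs catalyst) gives the E enal F7.
- An intramolecular Nozaki–Hiyama–Kishi reaction (CrCl2, NiCl2 cat., DMSO/THF, high dilution) closes the ring at C3–C4 to the allylic alcohol F8.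
- Dess–Martin oxidation gives the E enone F9.
- Irradiation at 350 nm isomerises C1=C2 to the Z enone 22, which closes to 23.

Step 7. Facial selectivity or conversion may be poor with this γ-branched enal, and methyl transfer from Me2Zn could compete. The fallback sets out from 9 and 10 and returns at 12. Addition of the lithium acetylide of 10 (n-BuLi, THF, −78 °C) gives the C6 epimer mixture F10. Epoxidation under the conditions of step 8, stopped near half conversion (kinetic resolution, whose sense does not depend on the alkynylation), converts only the 4S epimer into 12 and leaves the 4R epimer F11.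

## Further compounds

F1 | step 16 | 3-hydroxy-1-oxo keto hemiketal (C1 ketone, C2 methylene, C3 hemiketal) | CCOP(=O)(OCC)[C@@H]1C(=O)O[C@@H]2/C=C(/CO[Si](C)(C)C(C)(C)C)[C@]3(O)CC(=O)[C@](C)(C[C@@H](OC(=O)[C@H](C)CC)[C@@H]12)O3
F2 | step 10 | allyl malonate of 12 at O6 | C=CCOC(=O)CC(=O)O[C@H](C#CCO[Si](C)(C)C(C)(C)C)[C@H]1O[C@@H]1C[C@](C)(O[Si](CC)(CC)CC)C=C
F3 | step 10 | α-allyloxycarbonyl γ-lactone with free C8 hydroxyl (C11 epimers) | C=CCOC(=O)C1C(=O)O[C@H](C#CCO[Si](C)(C)C(C)(C)C)[C@H]1[C@H](O)C[C@](C)(O[Si](CC)(CC)CC)C=C
F4 | step 10 | nor-lactone with C11 methylene and free C8 hydroxyl | C1C(=O)O[C@H](C#CCO[Si](C)(C)C(C)(C)C)[C@H]1[C@H](O)C[C@](C)(O[Si](CC)(CC)CC)C=C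
F5 | step 10 | 8-O-[(2R)-2-methylbutanoyl] nor-lactone | C1C(=O)O[C@H](C#CCO[Si](C)(C)C(C)(C)C)[C@H]1[C@H](OC(=O)[C@H](C)CC)C[C@](C)(O[Si](CC)(CC)CC)C=C
F6 | step 14 | C4 alkenyl iodide (iodine in place of tin in 20) | CCOP(=O)(OCC)[C@@H]1C(=O)O[C@H](/C=C(/CO[Si](C)(C)C(C)(C)C)I)[C@H]1[C@H](OC(=O)[C@H](C)CC)C[C@](C)(O)C=C
F7 | step 15 | (1E)-enal alkenyl iodide (C10 carbinol carrying CH=CH–CHO) | CCOP(=O)(OCC)[C@@H]1C(=O)O[C@H](/C=C(/CO[Si](C)(C)C(C)(C)C)I)[C@H]1[C@H](OC(=O)[C@H](C)CC)C[C@](C)(O)/C=C/C=O
F8 | step 15 | (1E,4Z)-3,10-dihydroxy ten-membered diene (C3 epimers) | CCOP(=O)(OCC)[C@@H]1C(=O)O[C@@H]2/C=C(/CO[Si](C)(C)C(C)(C)C)C(O)/C=C/[C@@](C)(O)C[C@@H](OC(=O)[C@H](C)CC)[C@@H]12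
F9 | step 15 | (1E,4Z)-10-hydroxy-3-oxo ten-membered dienone | CCOP(=O)(OCC)[C@@H]1C(=O)O[C@@H]2/C=C(/CO[Si](C)(C)C(C)(C)C)C(=O)/C=C/[C@@](C)(O)C[C@@H](OC(=O)[C@H](C)CC)[C@@H]12
F10 | step 7 | C6 epimer mixture of 11 | OC(C#CCO[Si](C)(C)C(C)(C)C)/C=C/C[C@](C)(O[Si](CC)(CC)CC)C=C
F11 | step 7 | (4R,5E,8S) epimer of 11 | O[C@@H](C#CCO[Si](C)(C)C(C)(C)C)/C=C/C[C@](C)(O[Si](CC)(CC)CC)C=C
A1 | alternative 1 | eight-membered cis-enone nor-lactone with C10–O ynol ether | C1C(=O)O[C@@H]2/C=C\C(=O)[C@](C)(C[C@@H](OC(=O)[C@H](C)CC)[C@@H]12)OC#CCO[Si](C)(C)C(C)(C)C
A2 | alternative 1 | 13-nor 15-O-silyl furanone lactone | C1C(=O)O[C@@H]2/C=C(/CO[Si](C)(C)C(C)(C)C)C3=CC(=O)[C@](C)(C[C@@H](OC(=O)[C@H](C)CC)[C@@H]12)O3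
A3 | alternative 2 | C1 aldehyde with C3–O β-alkoxy crotonate and iodoalkene | O=CC[C@H](O/C(C)=C/C(=O)OC)/C(CO[Si](C)(C)C(C)(C)C)=C\I
A4 | alternative 2 | 2,2,5-trisubstituted tetrahydrofuran-3-one | COC(=O)C[C@]1(C)O[C@@H](CC1=O)/C(CO[Si](C)(C)C(C)(C)C)=C\I
A5 | alternative 3 | nor-lactone vinyl carbinol vinyl ketone | C1C(=O)O[C@H](/C=C(/CO[Si](C)(C)C(C)(C)C)C(=O)C=C)[C@H]1[C@H](OC(=O)[C@H](C)CC)C[C@](C)(O)C=C
A6 | alternative 3 | oxygen-bridged 3-hydroxy-1-ene nor-lactone hemiketal | C1C(=O)O[C@@H]2/C=C(/CO[Si](C)(C)C(C)(C)C)[C@]3(O)/C=C\[C@](C)(C[C@@H](OC(=O)[C@H](C)CC)[C@@H]12)O3
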